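You read each flask at 25 d, and what you want then is the target counted in all its forms, set against the reagent you put in.

all flasks: substrate 10 mM

| flask | reagent | remark | time |
|---|---|---|---|
| Wednesday's | 0.049 equiv | run made earlier |  |
| Thursday's | 4.4 equiv | run made earlier |  |
| zeta | 0.0400 equiv |  | 25 d |
| delta | 0.100 equiv |  | 25 d |
| alpha | 0.300 equiv |  | 25 d |
| beta | 1.00 equiv |  | 25 d |
| eta | 3.00 equiv |  | 25 d |

| run | time / d | target / % |
|---|---|---|
| Wednesday's | 1.67 | 4 |
| Wednesday's | 5.00 | 2 |
| Wednesday's | 8.00 | 0 |
| Wednesday's | 15.0 | 6 |
| Wednesday's | 20.0 | 2 |
| Wednesday's | 25.0 | 0 |
| Thursday's | 2.08 | 30 |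
| Thursday's | 3.00 | 30 |
| Thursday's | 6.00 | 34 |
| Thursday's | 10.0 | 40 |
| Thursday's | 15.0 | 45 |
| Thursday's | 25.0 | 60 |

(scatter of a reading: 2 percentage points)

- amount of target at the end, in percent of the substrate charged for zeta, delta, alpha, beta, eta, in this order
- how that number moves from the first to the last of them (falls, then rises / hardly changes / rises, then falls / falls all the way / rises all the way)

- a reading or a percentage of target counts all its forms, free or not
- "hardly changes" means that all values lie within two and a half points (for a concentration: within two and a half percent of the largest)

No rate constant is on hand, but the charge is. If each target takes one reagent, which is my assumption, then a flask short of reagent has the reagent as its limiting reagent. The useful question there is less how fast the step runs than what share of the reagent ends as target. Wednesday's readings show no trend and average 2.33% from a charge of 0.049 equiv. That gives 47.6%, the reagent yield: target at the reading per reagent charged. With the scatter of a mean of 6 readings, it is good to about 16.7% of the reagent charged, as a reading and no better.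

My first answer is this yield times the equivalents: 1.90% for zeta, 4.76% for delta, 14.3% for alpha and 47.6% for beta. For eta it gives 143%, more than the substrate charged, so that answer has to go back in and be corrected. Thursday's flask, with 4.4 equiv, reads 60% at 25.0 d, a reagent yield of 13.6%, far below Wednesday's. At my yield that reading takes 1.26 equivalents of reagent. Beta has fewer than that and stays on the reagent line, while eta has more, so I put eta at Thursday's 60%.

The forecast gives 2%, 5%, 11%, 23% and 44%, a row that rises all the way, reckoned as a burst plus a drift, where the “burst grows less than proportionally with reagent”. It agrees with my row in direction, but its beta value lies well under mine.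

The flasks give 2.20%, 5.49%, 16.2%, 45.3% and 56.6%, so the row rises all the way, with beta at 45.3% against the forecast's 23%.

substrate + reagent ⇌ side product (K = 1700 L mol⁻¹, k = 0.0980 L mol⁻¹ min⁻¹); substrate + reagent → target (k = 0.0370 L mol⁻¹ min⁻¹); substrate ⇌ intermediate A (K = 0.250, k = 1.00 × 10⁻⁴ min⁻¹); intermediate A ⇌ intermediate B (K = 8.10, k = 0.00380 min⁻¹); crystals ⇌ target, rate k5*(cs5 - [target]) while solid is left; crystals form when [target] > cs5 (solubility = 4.00 mM, k = 0.00460 min⁻¹) The reagent yield of zeta comes to 55.0% and that of alpha to 54.0%, against the 47.6% read from Wednesday's run. In zeta, substrate enters intermediate A 6.8 times as fast as it enters target at the start, forward step alone, and 120 times as fast at 25.0 d. Zeta ends with 59.0% as intermediate B and 29.9% as substrate, beside 5.7% of its own charge of reagent.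

The runs come from a simulation from invented constants, and the scatter is random.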